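## Structural features

The target is a biflavonoid joined through one oxygen. One half is a (2S)-5-hydroxy-7-methoxyflavanone (rings A and C with a saturated C2–C3 and a para-substituted ring B at C2). The other half is kaempferol, a 5,7-dihydroxy-2-(4-hydroxyphenyl)chromen-4-one. The linking oxygen is both O4' of the flavanone ring B and the C3 oxygen of the flavonol, so the link is an ether between an aryl carbon and the fully substituted enol carbon C3 of the flavonol pyranone. There is a single stereocentre, C2 of the flavanone, with no stereocentre next to it. It is benzylic, β to the C4 ketone and bonded to the ring oxygen, so base, strong acid or heat can open ring C to a 2'-hydroxychalcone and racemise it. Four phenols (three on the flavonol, one on the flavanone) are oxidisable and must be kept distinct from the one 7-O-methyl group, and the flavanone C2–O1 bond is a benzylic ether that over-reduction can break. The real difficulty is twofold: the hindered 3-O-aryl ether on the tetrasubstituted C2=C3 of the flavonol, and the late, mild, enantioselective creation of C2. The key step exploits the fact that flavonol ring A (C4a, C5 to C8, C8a, with oxygens at C5, C7 and O1) is simply phloroglucinol. Its threefold symmetry lets ring C, already carrying the C3 aryl ether and the C2 aryl group, be annulated onto the free triphenol through C4–C4a and O1–C2 with no regiochemical question.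

## Logic of the disconnections

15 to 14: only the four O–benzyl bonds are cut. The phenols would interfere with the alkylations and the palladium chemistry, and one neutral operation at the end spares the base-labile C2 centre. The forward step must stop at the ethers and leave the benzylic C2–O1 bond, the ketone and the flavonol C2=C3 alone.

14 to 9 + 13: the bond between the flavanone stereocentre C2 and ring B is cut. It is the one bond at the stereocentre that a chiral catalyst can form face-selectively, and the cut divides the molecule into two achiral halves of similar size. The forward step needs aryl transfer to one face of the β-carbon of an electron-rich enone, with no reaction at the tetrasubstituted flavonol enone.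

9 to 8: the C–B bond is traced back to C–Br. A bromide is inert to the thermal annulation and to alkylation, so it can be carried from the first step. The forward step must deliver the free boronic acid without touching benzyl ethers or the pyranone.

8 to 7: the 5-O and 7-O benzyl bonds are cut, because the annulation leaves ring A as free phenols. The forward step must also alkylate the chelated 5-OH.

7 to 3 + 4: C4–C4a and O1–C2 of flavonol ring C are cut. This removes the pyranone in one stroke and leaves the awkward C3–O–aryl ether inside an acyclic fragment. One partner becomes the symmetrical, unprotected 4. The forward step must acylate the ring carbon before anything attacks the ketone, and must stop after one annulation.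

3 to 1 + 2: the bond between the α-carbon and the ketone carbonyl is cut. The aryl ether oxygen is already present in 1, so the flavonol C3–O bond never has to be made at an sp2 carbon. The forward step needs C-acylation over O-acylation and no second acylation.

13 to 11 (through 12): O1–C2 and C2–C3 of the chromone are cut, which removes one carbon and leaves a 2-hydroxyacetophenone. The forward step needs condensation at the methyl group and closure by the one free phenol.

11 to 10: one O–benzyl bond is cut, giving a commercial acetophenone with two equivalent phenols. The forward step must stop at the monoether.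

## Other disconnections considered

Alternative 1: The cut is C4a–C8a of flavanone ring A, which is folded from a chain instead of being bought. Pyranone A1 would be opened by Mg(OMe)2 in methanol; the methylene between the two ketones then attacks the ester carbonyl (Claisen-type closure and aromatisation) to give the acylphloroglucinol monomethyl ether A2. Desilylation and Mitsunobu closure with inversion, (3R) to (2S), would give A3, and hydrogenolysis would give 15.
- In favour: the 5-OH/7-OMe pattern comes directly from the pyranone methoxy group, so no phenols need to be differentiated. This is better than the chosen plan, which needs step 5. No boronic acid is consumed.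
- Against: the β-silyloxy ketone sits in basic methanol, where E1cB loss of silanolate to a chalcone-type enone would erase the stereocentre. The flavonol pyranone is exposed to methoxide. The Mitsunobu closure at a para-aryloxy benzylic carbinol can leak through ionisation.
- Comparison: like the two other alternatives, this one concerns the flavanone half and would draw its flavonol aryl ether from 8, so it competes with steps 4 to 8, not with step 2. It constructs an aromatic ring that 10 already supplies. It equals the chosen plan in using a symmetrical trioxygenated ring to avoid regiochemistry. Its mechanism is anionic and basic, where the chosen key step is neutral and thermal. A1 needs formylation, an enantioselective aldol addition and silylation before its key step, so it runs several operations longer.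

Alternative 2: The cut is O1–C2 of the flavanone. A cinchona-derived bifunctional thiourea would catalyse intramolecular oxa-Michael addition of the 2'-phenol of arylidene ketoester A4 to give the trans ester A5. Acid-mediated loss of the tert-butyl ester and decarboxylation would converge on 14.
- In favour: the closure is intramolecular, metal-free and run at ambient temperature. The advanced fragment enters as an aldehyde, so none is lost to protodeboronation. These points are better than the chosen plan.
- Against: the aroyl group of A4 is flanked by two ortho oxygens and twisted out of conjugation, which may weaken catalyst binding. The decarboxylation needs acid and heat on a flavanone whose ring B is electron-rich, which invites racemisation by ring opening.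
- Comparison: both plans set C2 catalytically by conjugate addition to an enone in the last skeletal step, so they are equal in mechanism type and in lateness. A4 needs formylation, a C-acylation and a Knoevenagel condensation from 8 and 11, and a decarboxylation follows, so this route is about two operations longer.

Alternative 3: The cut is C4–C4a of the flavanone. Acid A6, activated with trifluoroacetic anhydride, would acylate the ortho carbon of its own dimethoxyphenyl ether to give A7. Chelation-controlled cleavage of the 5-O-methyl ether and debenzylation would follow to reach 15.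
- In favour: no bond to the stereocentre is made or broken in the ring closure. The two ortho positions are equivalent and the arene is very electron-rich, so the closure is regiochemically clean. In its use of symmetry it equals the chosen plan.
- Against: the benzylic aryl ether with a para-aryloxy donor is exposed to strong acid, where ionisation would lead to racemisation or elimination to a cinnamic acid. The stereocentre must first be made by Mitsunobu etherification of a benzylic alcohol, which competes with elimination. The 5-OMe/7-OMe distinction is postponed to a Lewis acid step that can open ring C.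
- Comparison: the chosen plan forms C2 by catalyst control, and the only group it has to differentiate, the pair of phenols in 10, is dealt with in the first step of the chromone branch. A6 needs formylation, an enantioselective acetate aldol addition, etherification with inversion and ester hydrolysis, so this route is longer by about two operations.

Key step: step 2

Remarks on the chemistry, one per line:
- The key-step equation balances as 3 + 4 → 7 + ethanol + water. The connectivity of precursor and product was checked atom by atom and needs no correction.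
- Design change: the ketoester carries its para oxygen as a benzyl ether, not as a free phenol. A free phenol would compete with 4 for the acylketene, and an acetate would not survive the ester enolate. The benzyl group is needed later anyway, so one deprotection and one alkylation are saved. The ethyl ester is kept because it releases the acylketene only once 4 is molten.
- Design change: the bromide is converted directly into the boronic acid, because the cationic divalent palladium catalyst of step 7 transmetalates boronic acids, not pinacol esters.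
- Assumption: the sense of induction of the pyridine-oxazoline ligand on chromones is taken to parallel that on cyclic enones, so the (R)-ligand should give the (2S)-flavanone. If a model run shows the opposite, the (S)-ligand is used.
- Assumption: 1 and 2 are purchased as such.

## Route

Step 1
Reactants: 1 ethyl (4-bromophenoxy)acetate; 2 4-(benzyloxy)benzoyl chloride
Product: 3 ethyl 3-[4-(benzyloxy)phenyl]-2-(4-bromophenoxy)-3-oxopropanoate (racemic; C2 enolisable)
Conditions: 1 (2.0 equiv), LiN(SiMe3)2 (2.0 equiv), THF, −78 °C; then 2 (1.0 equiv), −78 to −20 °C; aq NH4Cl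
Reagents that add atoms: none
Why: Crossed Claisen-type C-acylation of a lithium ester enolate by a non-enolisable aroyl chloride; the second equivalent of enolate deprotonates 3 as it forms, which prevents a second acylation, and the surplus 1 is recovered. The aryl bromide and benzyl ether are inert to the amide base at −78 °C.

Step 2
Reactants: 3 ethyl 3-[4-(benzyloxy)phenyl]-2-(4-bromophenoxy)-3-oxopropanoate; 4 phloroglucinol (anhydrous)
Product: 7 2-[4-(benzyloxy)phenyl]-3-(4-bromophenoxy)-5,7-dihydroxy-4H-chromen-4-one, via acylketene 5 (not isolated), via aryl diketone 6 (not isolated)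
Conditions: 4 (3 equiv), neat melt, Ar sweep, 230–240 °C, 15–30 min (or microwave, 240 °C, 5 min); hot-water trituration
Reagents that add atoms: none
Why: On heating, the enol of 3 expels ethanol to give acylketene 5, which is why the melt temperature is needed. Phloroglucinol, the most nucleophilic simple phenol, traps 5 at a ring carbon, either directly or by reversible O-acylation followed by acyl transfer to carbon, to give aryl diketone 6, which is held by a hydrogen bond between the new ketone and an ortho phenol. That phenol adds to the aroyl ketone in a 6-exo-trig closure to a 2-hydroxyflavanone hemiketal, and loss of water gives the aromatic 4-pyranone, which makes the sequence irreversible. The closest known reaction type is the catalyst-free thermal condensation of phenols with β-ketoesters to chromones (Mentzer pyrone synthesis), which is established for phloroglucinol with aroylacetates and has been applied to α-substituted aroylacetates. No stereocentre is formed, and the labile α-centre of 3 ends as sp2 C3. The step needs chromone and not coumarin formation, which the absence of acid secures because the ketene carbon is then attacked before the ketone; it needs a single annulation, which excess 4 and deactivation of ring A by the new carbonyl secure; regiochemistry does not arise because 4 is symmetrical. The benzyl ether removes the only other nucleophile from the ketoester, and the aryl bromide and diaryl ether are inert to neutral heat.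

Step 3
Reactants: 7 2-[4-(benzyloxy)phenyl]-3-(4-bromophenoxy)-5,7-dihydroxy-4H-chromen-4-one
Product: 8 5,7-bis(benzyloxy)-2-[4-(benzyloxy)phenyl]-3-(4-bromophenoxy)-4H-chromen-4-one
Conditions: BnBr (3 equiv), K2CO3 (4 equiv), n-Bu4NI (10 mol%), DMF, 70 °C
Reagents that add atoms: benzyl bromide, BrCc1ccccc1
Why: Williamson etherification; the 7-OH reacts first, and the chelated 5-OH follows with excess halide, iodide catalysis and heat in a dipolar solvent.

Step 4
Reactants: 8 5,7-bis(benzyloxy)-2-[4-(benzyloxy)phenyl]-3-(4-bromophenoxy)-4H-chromen-4-one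
Product: 9 {4-[(5,7-bis(benzyloxy)-2-[4-(benzyloxy)phenyl]-4-oxo-4H-chromen-3-yl)oxy]phenyl}boronic acid
Conditions: B2(OH)4 (3 equiv), PdCl(XPhos)(2'-aminobiphenyl-2-yl) (2 mol%), XPhos (4 mol%), KOAc (3 equiv), EtOH/THF, 80 °C; aq work-up
Reagents that add atoms: tetrahydroxydiboron, OB(O)B(O)O
Why: Miyaura-type borylation with tetrahydroxydiboron: zerovalent palladium inserts into the C–Br bond, acetate-assisted transmetalation from boron and reductive elimination give the arylboronic acid directly. Benzyl ethers, the diaryl ether and the pyranone are spectators.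

Step 5
Reactants: 10 2',6'-dihydroxy-4'-methoxyacetophenone
Product: 11 1-[2-(benzyloxy)-6-hydroxy-4-methoxyphenyl]ethan-1-one
Conditions: BnBr (1.05 equiv), K2CO3 (1.1 equiv), acetone, reflux
Reagents that add atoms: benzyl bromide, BrCc1ccccc1
Why: Williamson etherification of one of two equivalent phenols; once the first is capped, the remaining phenol is locked in a hydrogen bond to the ketone and is far less nucleophilic, which stops the reaction at the monoether.

Step 6
Reactants: 11 1-[2-(benzyloxy)-6-hydroxy-4-methoxyphenyl]ethan-1-one
Product: 13 5-(benzyloxy)-7-methoxy-4H-chromen-4-one, via enaminone 12 (not isolated)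
Conditions: Me2NCH(OMe)2, toluene, 100 °C; concentrate; conc. HCl, CH2Cl2, rt
Reagents that add atoms: N,N-dimethylformamide dimethyl acetal, COC(OC)N(C)C
Why: Enaminone formation at the acetyl methyl group, then acid-promoted 6-endo-trig addition of the phenol to the enaminone and loss of dimethylamine, the standard chromone synthesis from 2-hydroxyacetophenones. The aryl benzyl ether tolerates brief acid at room temperature.

Step 7
Reactants: 9 {4-[(5,7-bis(benzyloxy)-2-[4-(benzyloxy)phenyl]-4-oxo-4H-chromen-3-yl)oxy]phenyl}boronic acid; 13 5-(benzyloxy)-7-methoxy-4H-chromen-4-one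
Product: 14 (2S)-5-(benzyloxy)-2-{4-[(5,7-bis(benzyloxy)-2-[4-(benzyloxy)phenyl]-4-oxo-4H-chromen-3-yl)oxy]phenyl}-7-methoxy-2,3-dihydro-4H-chromen-4-one
Conditions: 13 (2 equiv), Pd(OCOCF3)2 (10 mol%), (R)-4-tert-butyl-2-(pyridin-2-yl)-4,5-dihydro-1,3-oxazole (12 mol%), NH4PF6 (30 mol%), H2O (5 equiv), ClCH2CH2Cl, 60 °C
Reagents that add atoms: none
Why: Asymmetric conjugate addition of an arylboronic acid to a chromone under a cationic divalent palladium pyridine-oxazoline catalyst: transmetalation, enantio-determining insertion of the chromone C2=C3 into the aryl–palladium bond, and protonolysis of the palladium enolate by water. The tert-butyl group of the (R)-ligand shields one face so that the aryl group should arrive on the face that gives (2S). Only the C2-unsubstituted chromone 13 can insert; the tetrasubstituted flavonol enone of 9 cannot.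

Step 8
Reactants: 14 (2S)-5-(benzyloxy)-2-{4-[(5,7-bis(benzyloxy)-2-[4-(benzyloxy)phenyl]-4-oxo-4H-chromen-3-yl)oxy]phenyl}-7-methoxy-2,3-dihydro-4H-chromen-4-one
Product: 15 (2S)-2-{4-[(5,7-dihydroxy-2-(4-hydroxyphenyl)-4-oxo-4H-chromen-3-yl)oxy]phenyl}-5-hydroxy-7-methoxy-2,3-dihydro-4H-chromen-4-one
Conditions: H2 (1 atm), 10% Pd/C, EtOAc/THF, rt
Reagents that add atoms: none
Why: Hydrogenolysis of four aryl benzyl ethers under neutral conditions, which leave the base-labile C2 centre, the methyl ether, the flavanone ketone and the tetrasubstituted flavonol C2=C3 untouched. The reaction is stopped at full debenzylation so that the benzylic C2–O1 bond is not cleaved.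

## Compound list

1 | ethyl (4-bromophenoxy)acetate | CCOC(=O)COc1ccc(Br)cc1 | starting material
2 | 4-(benzyloxy)benzoyl chloride | O=C(Cl)c1ccc(OCc2ccccc2)cc1 | starting material
3 | ethyl 3-[4-(benzyloxy)phenyl]-2-(4-bromophenoxy)-3-oxopropanoate (racemic) | CCOC(=O)C(Oc1ccc(Br)cc1)C(=O)c1ccc(OCc2ccccc2)cc1 | intermediate
4 | phloroglucinol | Oc1cc(O)cc(O)c1 | starting material
5 | 3-[4-(benzyloxy)phenyl]-2-(4-bromophenoxy)-3-oxoprop-1-en-1-one (acylketene) | O=C=C(Oc1ccc(Br)cc1)C(=O)c1ccc(OCc2ccccc2)cc1 | intermediate (not isolated)
6 | 3-[4-(benzyloxy)phenyl]-2-(4-bromophenoxy)-1-(2,4,6-trihydroxyphenyl)propane-1,3-dione | O=C(c1ccc(OCc2ccccc2)cc1)C(Oc1ccc(Br)cc1)C(=O)c1c(O)cc(O)cc1O | intermediate (not isolated)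
7 | 2-[4-(benzyloxy)phenyl]-3-(4-bromophenoxy)-5,7-dihydroxy-4H-chromen-4-one | O=c1c(Oc2ccc(Br)cc2)c(-c2ccc(OCc3ccccc3)cc2)oc2cc(O)cc(O)c12 | intermediate
8 | 5,7-bis(benzyloxy)-2-[4-(benzyloxy)phenyl]-3-(4-bromophenoxy)-4H-chromen-4-one | O=c1c(Oc2ccc(Br)cc2)c(-c2ccc(OCc3ccccc3)cc2)oc2cc(OCc3ccccc3)cc(OCc3ccccc3)c12 | intermediate
9 | {4-[(5,7-bis(benzyloxy)-2-[4-(benzyloxy)phenyl]-4-oxo-4H-chromen-3-yl)oxy]phenyl}boronic acid | OB(O)c1ccc(Oc2c(-c3ccc(OCc4ccccc4)cc3)oc3cc(OCc4ccccc4)cc(OCc4ccccc4)c3c2=O)cc1 | intermediate
10 | 2',6'-dihydroxy-4'-methoxyacetophenone | COc1cc(O)c(C(C)=O)c(O)c1 | starting material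
11 | 1-[2-(benzyloxy)-6-hydroxy-4-methoxyphenyl]ethan-1-one | COc1cc(O)c(C(C)=O)c(OCc2ccccc2)c1 | intermediate
12 | (2E)-1-[2-(benzyloxy)-6-hydroxy-4-methoxyphenyl]-3-(dimethylamino)prop-2-en-1-one | COc1cc(O)c(C(=O)/C=C/N(C)C)c(OCc2ccccc2)c1 | intermediate (not isolated)
13 | 5-(benzyloxy)-7-methoxy-4H-chromen-4-one | COc1cc(OCc2ccccc2)c2c(c1)occc2=O | intermediate
14 | (2S)-5-(benzyloxy)-2-{4-[(5,7-bis(benzyloxy)-2-[4-(benzyloxy)phenyl]-4-oxo-4H-chromen-3-yl)oxy]phenyl}-7-methoxy-2,3-dihydro-4H-chromen-4-one | COc1cc(OCc2ccccc2)c2c(c1)O[C@H](c1ccc(Oc3c(-c4ccc(OCc5ccccc5)cc4)oc4cc(OCc5ccccc5)cc(OCc5ccccc5)c4c3=O)cc1)CC2=O | intermediate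
15 | (2S)-2-{4-[(5,7-dihydroxy-2-(4-hydroxyphenyl)-4-oxo-4H-chromen-3-yl)oxy]phenyl}-5-hydroxy-7-methoxy-2,3-dihydro-4H-chromen-4-one | COc1cc(O)c2c(c1)O[C@H](c1ccc(Oc3c(-c4ccc(O)cc4)oc4cc(O)cc(O)c4c3=O)cc1)CC2=O | target

## Step count and least certain steps

Total step count: 8. Longest linear sequence: 6 steps (steps 1, 2, 3, 4, 7 and 8); the chromone branch (steps 5 and 6) joins at step 7.

**Step 2 (key step).** The acylketene may be consumed by paths other than C-acylation: dimerisation, O-acylation that does not migrate, or hydrolysis by the water of cyclodehydration followed by decarboxylation. The α-aryloxy group makes this ketene more hindered and less electrophilic than that of a simple aroylacetate, and the benzyl group may migrate in a phenolic melt at 240 °C.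

Fallback, from 4 back to 7:
- Hoesch acylation of 4 with (4-bromophenoxy)acetonitrile (ZnCl2, HCl gas, Et2O, 0 °C) would precipitate 2-(4-bromophenoxy)-1-(2,4,6-trihydroxyphenyl)ethan-1-iminium chloride F1.
- Boiling water would hydrolyse it to 2-(4-bromophenoxy)-1-(2,4,6-trihydroxyphenyl)ethan-1-one F2.
- Separately, 2 and potassium 4-(benzyloxy)benzoate in THF would give 4-(benzyloxy)benzoic anhydride F3.
- Allan–Robinson fusion of F2 with F3 and potassium 4-(benzyloxy)benzoate at about 175 °C should give 2-[4-(benzyloxy)phenyl]-3-(4-bromophenoxy)-5-hydroxy-4-oxo-4H-chromen-7-yl 4-(benzyloxy)benzoate F4.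
- Brief saponification (KOH, aqueous EtOH, then dilute acid) returns to the route at 7.

**Step 7.** Insertion into the doubly donor-substituted, peri-benzyloxy chromone may be slow, so that protodeboronation and oxidative homocoupling of the boronic acid outrun it. Facial discrimination may also be eroded by the bulk of the aryl partner.

Fallback, from 8 back to 14, using 11:
- Reductive carbonylation of 8 (Pd(OAc)2, di(1-adamantyl)-n-butylphosphine, TMEDA, CO/H2, toluene, 100 °C) would give 4-[(5,7-bis(benzyloxy)-2-[4-(benzyloxy)phenyl]-4-oxo-4H-chromen-3-yl)oxy]benzaldehyde F5.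
- Claisen–Schmidt condensation with 11 (KOH, EtOH/THF, rt) would give (2E)-1-[2-(benzyloxy)-6-hydroxy-4-methoxyphenyl]-3-{4-[(5,7-bis(benzyloxy)-2-[4-(benzyloxy)phenyl]-4-oxo-4H-chromen-3-yl)oxy]phenyl}prop-2-en-1-one F6.
- Oxa-Michael closure (NaOAc, EtOH, reflux) would give the racemic flavanone, rac-5-(benzyloxy)-2-{4-[(5,7-bis(benzyloxy)-2-[4-(benzyloxy)phenyl]-4-oxo-4H-chromen-3-yl)oxy]phenyl}-7-methoxy-2,3-dihydro-4H-chromen-4-one F7.
- Preparative chromatography on a chiral stationary phase would separate 14 from its (2R)-enantiomer, (2R)-5-(benzyloxy)-2-{4-[(5,7-bis(benzyloxy)-2-[4-(benzyloxy)phenyl]-4-oxo-4H-chromen-3-yl)oxy]phenyl}-7-methoxy-2,3-dihydro-4H-chromen-4-one F8, which is set aside. The route resumes at 14.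

**Step 4.** Protodebromination may compete, and material may be lost while the free boronic acid is isolated (dehydration to boroxine, streaking on silica), because the substrate is poorly soluble in the alcohol that the diboron reagent needs.

Fallback, from 8 back to 9: borylation with B2pin2 (PdCl2(dppf), KOAc, dioxane, 90 °C) would give the chromatographable 5,7-bis(benzyloxy)-2-[4-(benzyloxy)phenyl]-3-[4-(4,4,5,5-tetramethyl-1,3,2-dioxaborolan-2-yl)phenoxy]-4H-chromen-4-one F9. Oxidative cleavage of the pinacol ester (NaIO4, NH4OAc, acetone/H2O, rt) then returns to 9.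

**Step 8.** Reduction may go too far (opening of the benzylic C2–O1 bond of the flavanone), or it may stall at the hindered peri benzyl ethers when partly deprotected material precipitates.

Fallback, from 14 directly to 15: non-reductive Lewis acid debenzylation with BCl3 and pentamethylbenzene as cation scavenger (CH2Cl2, −78 °C), which spares the para methyl ether at that temperature. No new compound arises on the way (entry F0).

## Further compounds

F1 | step 2 | 2-(4-bromophenoxy)-1-(2,4,6-trihydroxyphenyl)ethan-1-iminium chloride | [NH2+]=C(COc1ccc(Br)cc1)c1c(O)cc(O)cc1O.[Cl-]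
F2 | step 2 | 2-(4-bromophenoxy)-1-(2,4,6-trihydroxyphenyl)ethan-1-one | O=C(COc1ccc(Br)cc1)c1c(O)cc(O)cc1O
F3 | step 2 | 4-(benzyloxy)benzoic anhydride | O=C(OC(=O)c1ccc(OCc2ccccc2)cc1)c1ccc(OCc2ccccc2)cc1
F4 | step 2 | 2-[4-(benzyloxy)phenyl]-3-(4-bromophenoxy)-5-hydroxy-4-oxo-4H-chromen-7-yl 4-(benzyloxy)benzoate | O=C(Oc1cc(O)c2c(c1)oc(-c1ccc(OCc3ccccc3)cc1)c(Oc1ccc(Br)cc1)c2=O)c1ccc(OCc2ccccc2)cc1
F5 | step 7 | 4-[(5,7-bis(benzyloxy)-2-[4-(benzyloxy)phenyl]-4-oxo-4H-chromen-3-yl)oxy]benzaldehyde | O=Cc1ccc(Oc2c(-c3ccc(OCc4ccccc4)cc3)oc3cc(OCc4ccccc4)cc(OCc4ccccc4)c3c2=O)cc1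
F6 | step 7 | (2E)-1-[2-(benzyloxy)-6-hydroxy-4-methoxyphenyl]-3-{4-[(5,7-bis(benzyloxy)-2-[4-(benzyloxy)phenyl]-4-oxo-4H-chromen-3-yl)oxy]phenyl}prop-2-en-1-one | COc1cc(O)c(C(=O)/C=C/c2ccc(Oc3c(-c4ccc(OCc5ccccc5)cc4)oc4cc(OCc5ccccc5)cc(OCc5ccccc5)c4c3=O)cc2)c(OCc2ccccc2)c1
F7 | step 7 | rac-5-(benzyloxy)-2-{4-[(5,7-bis(benzyloxy)-2-[4-(benzyloxy)phenyl]-4-oxo-4H-chromen-3-yl)oxy]phenyl}-7-methoxy-2,3-dihydro-4H-chromen-4-one | COc1cc(OCc2ccccc2)c2c(c1)OC(c1ccc(Oc3c(-c4ccc(OCc5ccccc5)cc4)oc4cc(OCc5ccccc5)cc(OCc5ccccc5)c4c3=O)cc1)CC2=O
F8 | step 7 | (2R)-5-(benzyloxy)-2-{4-[(5,7-bis(benzyloxy)-2-[4-(benzyloxy)phenyl]-4-oxo-4H-chromen-3-yl)oxy]phenyl}-7-methoxy-2,3-dihydro-4H-chromen-4-one | COc1cc(OCc2ccccc2)c2c(c1)O[C@@H](c1ccc(Oc3c(-c4ccc(OCc5ccccc5)cc4)oc4cc(OCc5ccccc5)cc(OCc5ccccc5)c4c3=O)cc1)CC2=O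
F9 | step 4 | 5,7-bis(benzyloxy)-2-[4-(benzyloxy)phenyl]-3-[4-(4,4,5,5-tetramethyl-1,3,2-dioxaborolan-2-yl)phenoxy]-4H-chromen-4-one | CC1(C)OB(OC1(C)C)c1ccc(Oc2c(-c3ccc(OCc4ccccc4)cc3)oc3cc(OCc4ccccc4)cc(OCc4ccccc4)c3c2=O)cc1
F0 | step 8 | none | none
A1 | alternative 1 | 6-[(4R)-4-{4-[(5,7-bis(benzyloxy)-2-[4-(benzyloxy)phenyl]-4-oxo-4H-chromen-3-yl)oxy]phenyl}-4-(tert-butyldimethylsilyloxy)-2-oxobutyl]-4-methoxy-2H-pyran-2-one | COc1cc(CC(=O)C[C@@H](O[Si](C)(C)C(C)(C)C)c2ccc(Oc3c(-c4ccc(OCc5ccccc5)cc4)oc4cc(OCc5ccccc5)cc(OCc5ccccc5)c4c3=O)cc2)oc(=O)c1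
A2 | alternative 1 | (3R)-3-{4-[(5,7-bis(benzyloxy)-2-[4-(benzyloxy)phenyl]-4-oxo-4H-chromen-3-yl)oxy]phenyl}-3-(tert-butyldimethylsilyloxy)-1-(2,6-dihydroxy-4-methoxyphenyl)propan-1-one | CC(C)(C)[Si](C)(C)O[C@@H](c1ccc(Oc3c(-c4ccc(OCc5ccccc5)cc4)oc4cc(OCc5ccccc5)cc(OCc5ccccc5)c4c3=O)cc1)CC(=O)c1c(O)cc(OC)cc1O
A3 | alternative 1 | (2S)-2-{4-[(5,7-bis(benzyloxy)-2-[4-(benzyloxy)phenyl]-4-oxo-4H-chromen-3-yl)oxy]phenyl}-5-hydroxy-7-methoxy-2,3-dihydro-4H-chromen-4-one | COc1cc(O)c2c(c1)O[C@H](c1ccc(Oc3c(-c4ccc(OCc5ccccc5)cc4)oc4cc(OCc5ccccc5)cc(OCc5ccccc5)c4c3=O)cc1)CC2=O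
A4 | alternative 2 | tert-butyl 2-[2-(benzyloxy)-6-hydroxy-4-methoxybenzoyl]-3-{4-[(5,7-bis(benzyloxy)-2-[4-(benzyloxy)phenyl]-4-oxo-4H-chromen-3-yl)oxy]phenyl}prop-2-enoate (alkene geometry not fixed) | COc1cc(O)c(C(=O)C(=Cc2ccc(Oc3c(-c4ccc(OCc5ccccc5)cc4)oc4cc(OCc5ccccc5)cc(OCc5ccccc5)c4c3=O)cc2)C(=O)OC(C)(C)C)c(OCc2ccccc2)c1
A5 | alternative 2 | tert-butyl (2S,3R)-5-(benzyloxy)-2-{4-[(5,7-bis(benzyloxy)-2-[4-(benzyloxy)phenyl]-4-oxo-4H-chromen-3-yl)oxy]phenyl}-7-methoxy-4-oxo-3,4-dihydro-2H-chromene-3-carboxylate (trans; C3 epimerisable) | COc1cc(OCc2ccccc2)c2c(c1)O[C@H](c1ccc(Oc3c(-c4ccc(OCc5ccccc5)cc4)oc4cc(OCc5ccccc5)cc(OCc5ccccc5)c4c3=O)cc1)[C@@H](C(=O)OC(C)(C)C)C2=O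
A6 | alternative 3 | (3S)-3-{4-[(5,7-bis(benzyloxy)-2-[4-(benzyloxy)phenyl]-4-oxo-4H-chromen-3-yl)oxy]phenyl}-3-(3,5-dimethoxyphenoxy)propanoic acid | COc1cc(OC)cc(O[C@H](c2ccc(Oc3c(-c4ccc(OCc5ccccc5)cc4)oc4cc(OCc5ccccc5)cc(OCc5ccccc5)c4c3=O)cc2)CC(=O)O)c1
A7 | alternative 3 | (2S)-2-{4-[(5,7-bis(benzyloxy)-2-[4-(benzyloxy)phenyl]-4-oxo-4H-chromen-3-yl)oxy]phenyl}-5,7-dimethoxy-2,3-dihydro-4H-chromen-4-one | COc1cc(OC)c2c(c1)O[C@H](c1ccc(Oc3c(-c4ccc(OCc5ccccc5)cc4)oc4cc(OCc5ccccc5)cc(OCc5ccccc5)c4c3=O)cc1)CC2=O
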